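Structural feature: in the oxolane (O1, C2 aryl, C3 CH2OH, C4 benzyl, C5), C2, C3 and the hydroxymethyl carbon are Cβ, Cα and C=O of 3,4,5-trimethoxycinnamaldehyde. O1, C5, C4 and the benzylic carbon are the O–CH2–C≡C chain of 3-(3,4,5-trimethoxyphenyl)prop-2-yn-1-ol.
Key disconnections: O1–C2 (reversible oxa-Michael addition to the enal iminium ion) and C3–C4 (enamine attack on the palladium-bound alkyne). Both bonds form in one amine/palladium [3+2] annulation that sets C2 and C3.
Late stage: CHO is reduced to CH2OH, then hydrogenation of the C4 benzylidene anti to the silylated C3 arm sets C4 (3,4-cis).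
Ring order: the oxolane is the only ring made, and it closes in the annulation. Both arenes are bought, and the alkynol comes from one Sonogashira coupling.

Key step: step 2

Assumption: the benzylidene alkene left by the key step is drawn E (aryl group cis to C3), as anti attack on a palladium-bound alkyne predicts. This geometry is erased by the later hydrogenation.

Step 1
Reactants: 1 5-iodo-1,2,3-trimethoxybenzene; 2 propargyl alcohol
Product: 3 3-(3,4,5-trimethoxyphenyl)prop-2-yn-1-ol
Conditions: PdCl2(PPh3)2 (2 mol %), CuI (4 mol %), Et3N, THF, rt, argon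
Reagents that add atoms: none
Why: Sonogashira coupling, in which zerovalent palladium inserts into the aryl–iodine bond of 1, the copper acetylide of 2 transmetalates and reductive elimination forms the aryl–alkyne bond; aryl iodides couple at room temperature even when electron-rich, and the free hydroxyl group is tolerated.

Step 2
Reactants: 3 3-(3,4,5-trimethoxyphenyl)prop-2-yn-1-ol; 4 (E)-3,4,5-trimethoxycinnamaldehyde
Product: 6 (2S,3S,4E)-2-(3,4,5-trimethoxyphenyl)-4-[(3,4,5-trimethoxyphenyl)methylidene]oxolane-3-carbaldehyde, via oxa-Michael adduct 5 (not isolated)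
Conditions: 3 (1.5 equiv), (S)-α,α-diphenylprolinol trimethylsilyl ether (20 mol %), PdCl2(MeCN)2 (10 mol %), PhCO2H (20 mol %), THF, 4 °C to rt; cold filtration through a short silica pad, crude 6 used at once
Reagents that add atoms: none
Why: Proposed new method: the amine and enal 4 form an iminium ion, alkynol 3 adds reversibly to its β-carbon (O1–C2) to give the enamine of 5, this enamine attacks the alkyne π-bound to divalent palladium anti to the metal (C3–C4), and protodepalladation of the vinylpalladium species plus hydrolysis of the iminium ion release 6 and both catalysts. The closest known reaction type is the merged chiral-amine/palladium dynamic kinetic asymmetric oxa-Michael/carbocyclization of enals with terminal propargylic alcohols; what is new is the aryl cap on the alkyne, which binds palladium less readily, hence the raised loading of the nitrile-ligated chloride. The single ring, the oxolane, closes 5-exo-dig, because the three-atom Cβ–O–CH2 tether brings the enamine carbon poorly to the distal alkyne carbon and because the 3,4,5-trimethoxyphenyl cap, whose para donor is offset by two meta methoxy groups, polarizes the alkyne too little to pull the attack 6-endo. C2 is controlled by the (S)-catalyst, whose CPh2(OSiMe3) group covers the Re face of Cβ so that oxygen enters on the Si face (2S), and because the addition reverts, any 2R adduct returns to 4 while the matched 2S enamine, whose tether lies on the open face, cyclizes faster. C3 is fixed in the ring closure, the E-enamine reacting on that same open face so that formyl ends trans to the C2 aryl group (3S), which is also the arrangement favoured should C3 epimerize. The selectivity most at stake is retention of the exocyclic alkene, since terminal alkynes are known to end as conjugated dihydrofuran aldehydes; here styrene conjugation with the aryl cap, the strain of a planar dienamine that would press this aryl group against the catalyst-bearing carbon, the low temperature and the immediate reduction should hold the alkene and C3 in place.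

Step 3
Reactants: 6 (2S,3S,4E)-2-(3,4,5-trimethoxyphenyl)-4-[(3,4,5-trimethoxyphenyl)methylidene]oxolane-3-carbaldehyde
Product: 7 [(2S,3R,4E)-2-(3,4,5-trimethoxyphenyl)-4-[(3,4,5-trimethoxyphenyl)methylidene]oxolan-3-yl]methanol
Conditions: NaBH4, MeOH/CH2Cl2, −20 °C, 15 min; aq NH4Cl
Reagents that add atoms: none
Why: Borohydride 1,2-reduction of an aldehyde is far faster at low temperature than removal of the doubly activated C3 proton, creates no stereocentre (the change from 3S to 3R is only a change of CIP priority), and takes C3 out of the α-position so that neither its configuration nor the alkene can move afterwards.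

Step 4
Reactants: 7 [(2S,3R,4E)-2-(3,4,5-trimethoxyphenyl)-4-[(3,4,5-trimethoxyphenyl)methylidene]oxolan-3-yl]methanol
Product: 8 tert-butyl(dimethyl){[(2S,3R,4E)-2-(3,4,5-trimethoxyphenyl)-4-[(3,4,5-trimethoxyphenyl)methylidene]oxolan-3-yl]methoxy}silane
Conditions: TBSCl, imidazole, DMF, rt
Reagents that add atoms: tert-butyldimethylsilyl chloride (TBSCl), CC(C)(C)[Si](C)(C)Cl
Why: Imidazole-promoted silylation of a primary alcohol, which enlarges the C3 arm and removes the hydroxyl group that could anchor the substrate to the hydrogenation catalyst on the wrong face, without touching a stereocentre.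

Step 5
Reactants: 8 tert-butyl(dimethyl){[(2S,3R,4E)-2-(3,4,5-trimethoxyphenyl)-4-[(3,4,5-trimethoxyphenyl)methylidene]oxolan-3-yl]methoxy}silane
Product: 9 tert-butyl(dimethyl){[(2S,3R,4R)-2-(3,4,5-trimethoxyphenyl)-4-[(3,4,5-trimethoxyphenyl)methyl]oxolan-3-yl]methoxy}silane
Conditions: H2 (1 atm), 10% Pd/C, EtOAc, rt, stopped after uptake of one equivalent
Reagents that add atoms: none
Why: Heterogeneous syn-hydrogenation of a trisubstituted styrenyl alkene under substrate control, in which allylic 1,3-strain with the aryl group of the E-benzylidene turns the adjacent CH2OTBS arm pseudoaxial over one face, so the alkene should adsorb by the other face and C4 receives hydrogen anti to that arm, leaving benzyl and CH2OTBS cis (4R).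

Step 6
Reactants: 9 tert-butyl(dimethyl){[(2S,3R,4R)-2-(3,4,5-trimethoxyphenyl)-4-[(3,4,5-trimethoxyphenyl)methyl]oxolan-3-yl]methoxy}silane
Product: 10 [(2S,3R,4R)-2-(3,4,5-trimethoxyphenyl)-4-[(3,4,5-trimethoxyphenyl)methyl]oxolan-3-yl]methanol
Conditions: TBAF, THF, 0 °C to rt
Reagents that add atoms: none
Why: Fluoride-induced desilylation, driven by the strong Si–F bond, runs under non-acidic conditions, so the acid-labile benzylic C2–O bond and all three stereocentres stay untouched.

Compound list
1 | 5-iodo-1,2,3-trimethoxybenzene | COc1cc(I)cc(OC)c1OC | starting material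
2 | propargyl alcohol (prop-2-yn-1-ol) | C#CCO | starting material
3 | 3-(3,4,5-trimethoxyphenyl)prop-2-yn-1-ol | COc1cc(C#CCO)cc(OC)c1OC | intermediate
4 | (E)-3,4,5-trimethoxycinnamaldehyde | COc1cc(/C=C/C=O)cc(OC)c1OC | starting material
5 | (3S)-3-(3,4,5-trimethoxyphenyl)-3-{[3-(3,4,5-trimethoxyphenyl)prop-2-yn-1-yl]oxy}propanal (oxa-Michael adduct, in equilibrium with its catalyst enamine) | O=CC[C@H](OCC#Cc1cc(OC)c(OC)c(OC)c1)c1cc(OC)c(OC)c(OC)c1 | intermediate
6 | (2S,3S,4E)-2-(3,4,5-trimethoxyphenyl)-4-[(3,4,5-trimethoxyphenyl)methylidene]oxolane-3-carbaldehyde (2,3-trans) | O=C[C@H]1/C(=C\c2cc(OC)c(OC)c(OC)c2)CO[C@@H]1c1cc(OC)c(OC)c(OC)c1 | intermediate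
7 | [(2S,3R,4E)-2-(3,4,5-trimethoxyphenyl)-4-[(3,4,5-trimethoxyphenyl)methylidene]oxolan-3-yl]methanol | OC[C@H]1/C(=C\c2cc(OC)c(OC)c(OC)c2)CO[C@@H]1c1cc(OC)c(OC)c(OC)c1 | intermediate
8 | tert-butyl(dimethyl){[(2S,3R,4E)-2-(3,4,5-trimethoxyphenyl)-4-[(3,4,5-trimethoxyphenyl)methylidene]oxolan-3-yl]methoxy}silane | CC(C)(C)[Si](C)(C)OC[C@H]1/C(=C\c2cc(OC)c(OC)c(OC)c2)CO[C@@H]1c1cc(OC)c(OC)c(OC)c1 | intermediate
9 | tert-butyl(dimethyl){[(2S,3R,4R)-2-(3,4,5-trimethoxyphenyl)-4-[(3,4,5-trimethoxyphenyl)methyl]oxolan-3-yl]methoxy}silane (2,3-trans, 3,4-cis) | COc1cc(C[C@H]2CO[C@H](c3cc(OC)c(OC)c(OC)c3)[C@H]2CO[Si](C)(C)C(C)(C)C)cc(OC)c1OC | intermediate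
10 | [(2S,3R,4R)-2-(3,4,5-trimethoxyphenyl)-4-[(3,4,5-trimethoxyphenyl)methyl]oxolan-3-yl]methanol (CNP0321241.1) | COc1cc(C[C@H]2CO[C@H](c3cc(OC)c(OC)c(OC)c3)[C@H]2CO)cc(OC)c1OC | target

Total step count: 6. Longest linear sequence: 6 steps (1 → 3 → 6 → 7 → 8 → 9 → 10).

Steps most likely to fail

**Step 2.**
- Three things may go wrong:
  - The disubstituted aryl alkyne may be activated too weakly by divalent palladium, so that the oxa-Michael equilibrium merely reverts.
  - Ring closure may drift toward the 6-endo mode.
  - The exocyclic alkene may migrate into conjugation with the formyl group through a dienamine, which would erase C3.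
- The fallback uses known chemistry, sets out from 3 and comes back at 7. It forms C3–C4 with a carbon radical instead of an enamine and never enters the aldehyde oxidation level.
- An Appel reaction (CBr4, PPh3, CH2Cl2, 0 °C) converts 3 into 5-(3-bromoprop-1-yn-1-yl)-1,2,3-trimethoxybenzene F1.
- Vinylmagnesium bromide adds to commercial 3,4,5-trimethoxybenzaldehyde to give racemic 1-(3,4,5-trimethoxyphenyl)prop-2-en-1-ol F2.
- Kinetic resolution with Candida antarctica lipase B and vinyl acetate acylates the enantiomer that places the aryl group in the large pocket. It should leave (1S)-1-(3,4,5-trimethoxyphenyl)prop-2-en-1-ol F3 beside (1R)-1-(3,4,5-trimethoxyphenyl)prop-2-en-1-yl acetate F4, which is removed by chromatography.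
- Williamson etherification of F3 with F1 (NaH, THF, 0 °C) keeps the carbinol centre and gives 1,2,3-trimethoxy-5-[(1S)-1-{[3-(3,4,5-trimethoxyphenyl)prop-2-yn-1-yl]oxy}prop-2-en-1-yl]benzene F5.
- mCPBA (CH2Cl2, rt) epoxidizes the vinyl group in preference to the alkyne. The product is 2-[(R)-(3,4,5-trimethoxyphenyl){[3-(3,4,5-trimethoxyphenyl)prop-2-yn-1-yl]oxy}methyl]oxirane F6. Its two oxirane epimers are equivalent here because that carbon becomes a planar radical.
- The trivalent titanium reagent Cp2TiCl (from Cp2TiCl2 and Zn, THF, rt) opens the oxirane reductively to the secondary β-titanoxy radical. This radical closes 5-exo-dig onto the aryl alkyne with the C2 aryl group pseudoequatorial (2,3-trans).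
- Hydrogen-atom transfer to the linear α-aryl vinyl radical from the open C5 side, followed by acidic work-up, should deliver 7.

**Step 5.**
- Facial selectivity may be poor, because the face that must meet the metal also carries the C2 aryl group.
- The alkene may also migrate into the ring on palladium with loss of C3, or the allylic C5–O and benzylic C2–O bonds may undergo hydrogenolysis.
- The fallback sets out from 8 and comes back at 9. Substrate control on a surface is replaced by catalyst control in solution.
- It is an asymmetric hydrogenation of the unfunctionalized trisubstituted aryl alkene with a cationic iridium phosphine–oxazoline complex: [Ir(cod)(tBu-PHOX)][B(3,5-(CF3)2C6H3)4], H2 (50 bar), CH2Cl2, rt.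
- Both ligand antipodes are available, and the one that reinforces delivery anti to the CH2OTBS arm is used. Such complexes leave benzylic ethers intact and cause little alkene migration.
- This fallback makes no new compound F0.

**Step 3.**
- The basic hydride medium may remove the C3 proton, which is both allylic and α to the formyl group, before hydride delivery. That would lead to epimerization or alkene migration.
- The fallback sets out from 6 and comes back at 10. The two reductions are run in the opposite order.
- Crude 6 is first hydrogenated in a neutral medium (H2, 1 atm, 10% Pd/C, EtOAc) anti to the formyl group. This gives (2S,3S,4R)-2-(3,4,5-trimethoxyphenyl)-4-[(3,4,5-trimethoxyphenyl)methyl]oxolane-3-carbaldehyde F7, in which C3–H is only an ordinary α-proton and conjugation is no longer possible.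
- NaBH4 (MeOH, 0 °C) then gives 10 directly, so silylation and desilylation are not needed.

Further compounds
F1 | step 2 | 5-(3-bromoprop-1-yn-1-yl)-1,2,3-trimethoxybenzene | COc1cc(C#CCBr)cc(OC)c1OC
F2 | step 2 | racemic 1-(3,4,5-trimethoxyphenyl)prop-2-en-1-ol | C=CC(O)c1cc(OC)c(OC)c(OC)c1
F3 | step 2 | (1S)-1-(3,4,5-trimethoxyphenyl)prop-2-en-1-ol | C=C[C@H](O)c1cc(OC)c(OC)c(OC)c1
F4 | step 2 | (1R)-1-(3,4,5-trimethoxyphenyl)prop-2-en-1-yl acetate | C=C[C@@H](OC(C)=O)c1cc(OC)c(OC)c(OC)c1
F5 | step 2 | 1,2,3-trimethoxy-5-[(1S)-1-{[3-(3,4,5-trimethoxyphenyl)prop-2-yn-1-yl]oxy}prop-2-en-1-yl]benzene | C=C[C@H](OCC#Cc1cc(OC)c(OC)c(OC)c1)c1cc(OC)c(OC)c(OC)c1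
F6 | step 2 | 2-[(R)-(3,4,5-trimethoxyphenyl){[3-(3,4,5-trimethoxyphenyl)prop-2-yn-1-yl]oxy}methyl]oxirane (both oxirane epimers) | C1OC1[C@H](OCC#Cc1cc(OC)c(OC)c(OC)c1)c1cc(OC)c(OC)c(OC)c1
F7 | step 3 | (2S,3S,4R)-2-(3,4,5-trimethoxyphenyl)-4-[(3,4,5-trimethoxyphenyl)methyl]oxolane-3-carbaldehyde | COc1cc(C[C@H]2CO[C@H](c3cc(OC)c(OC)c(OC)c3)[C@H]2C=O)cc(OC)c1OC
F0 | step 5 | none | none
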